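**Retrosynthetic overview**
1. Remove the acetate. Open the α-methylene δ-lactone by retro Pd/CO cyclocarbonylation to a tertiary allylic alcohol that carries an ethynyl group on the ester-bearing quaternary carbon.
2. The allylic alcohol and trisubstituted alkene come from a ring-C cyclopentenone by nucleophilic epoxidation, methylenation and SmI2 opening. The ethynyl group comes from electrophilic alkynylation of the cyclopentenone β-keto ester.
3. Ring C comes from an intramolecular aldol condensation of an acetoacetate side chain onto the ring-B ketone.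
4. Key step: two C–C bonds are cut together. A lactone O–CH radical closes ring B 6-endo onto a methacryloyl group. The resulting tertiary radical, at the methyl-bearing quaternary carbon, is captured by the silyl enol ether of methyl acetoacetate.
5. The radical precursor comes from C-acylation of a Diels–Alder adduct of a 2-silyloxy-1,1-dimethyldiene and (5R)-menthyloxybutenolide. Ring order: A + γ-lactone → B → C → δ-lactone.

Assumption: (−)-menthol is a recoverable chiral auxiliary. None of its atoms reach the target, so it is listed as a reagent.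
Locants used below (terpenoid style): the decalin is C1–C10, with C3 carbinol, C4 CMe2, C5 ring-fusion CH, C6 lactone O–CH, C7 CH2, C8 C–Me, C9, and C10 the ring-fusion carbon bearing the lactone C=O. Ring C is C8, C9, C11, C12, C13, and C13 bears CO2Me.

Step 1
Reactants: 1 4-methylpent-1-en-3-one
Product: 2 tert-butyl(dimethyl)[(4-methylpenta-1,3-dien-3-yl)oxy]silane
Conditions: TBSOTf, Et3N, Et2O, 0 °C
Reagents that add atoms: TBSOTf, CC(C)(C)[Si](C)(C)OS(=O)(=O)C(F)(F)F
Why: Soft enolisation (silyl triflate/amine) at the only enolisable C–H gives the 2-silyloxydiene as a single regioisomer, and no stereocentre is formed.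

Step 2
Reactants: 3 5-hydroxyfuran-2(5H)-one
Product: 4 (5R)-5-(l-menthyloxy)furan-2(5H)-one
Conditions: (−)-menthol, CSA (cat.), toluene, 110 °C (−H2O); crystallise from petroleum ether, re-equilibrate the mother liquor with acid
Reagents that add atoms: (−)-menthol, C[C@@H]1CC[C@H]([C@@H](C1)O)C(C)C
Why: Acid-catalysed acetalisation of the lactol followed by crystallisation-induced epimerisation (second-order asymmetric transformation) gives the single (5R)-acetal, which is the source of all absolute stereochemistry.

Step 3
Reactants: 4 (5R)-5-(l-menthyloxy)furan-2(5H)-one; 2 silyloxydiene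
Product: 5 cis-fused Diels–Alder lactone acetal
Conditions: 2 (3 equiv), BHT, toluene, sealed tube, 120 °C
Reagents that add atoms: none
Why: In this thermal Diels–Alder reaction the nucleophilic CMe2 terminus of the 2-silyloxydiene bonds to the butenolide β-carbon ("para" rule) and the diene adds anti to the menthyloxy group, which sets C5 and C10 with a cis ring fusion.

Step 4
Reactants: 5 Diels–Alder lactone acetal; 6 methacryloyl chloride
Product: 7 C10-methacryloyl lactone acetal
Conditions: LDA, THF, −78 °C; then 6, −78 °C
Reagents that add atoms: none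
Why: Claisen-type C-acylation of the fully substituted lithium lactone enolate takes place on the convex face that held H-10, so the C10 quaternary centre forms with retention of the cis-fused lactone and the product has no acidic H to scramble it.

Step 5
Reactants: 8 methyl acetoacetate
Product: 9 methyl 3-(trimethylsilyloxy)but-2-enoate
Conditions: TMSCl, Et3N, hexane, rt
Reagents that add atoms: TMSCl, C[Si](C)(C)Cl
Why: O-silylation of the β-keto ester enol gives a push–pull alkene whose CH carbon is the nucleophilic site, and no stereocentre is formed.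

Step 6
Reactants: 7 C10-methacryloyl lactone acetal; 9 methyl 3-(trimethylsilyloxy)but-2-enoate
Product: 12 tricyclic trione keto ester, via bromolactone 10 (not isolated), via TBS enol ether 11 (not isolated)
Conditions: AcBr, ZnBr2 (2 mol %), CH2Cl2, 0 °C, evaporate; 9 (10 equiv), fac-Ir(ppy)3 (1 mol %), MeCN (0.02 M), 450 nm, rt; then 1 M HCl, THF
Reagents that add atoms: acetyl bromide, CC(=O)Br (its Br sits in 10 only)
Why: Proposed new method: AcBr/ZnBr2 exchanges the acetal alkoxy group for bromide (acetal → α-bromo ether exchange, with menthyl acetate as the thermodynamic sink), excited Ir(ppy)3 reduces this glycosyl-bromide-like C–Br bond to the nucleophilic α-acyloxy C6 radical, that radical closes ring B by 6-endo-trig addition to the tethered methacryloyl CH2 (possible only on the lactone face carrying the acyl group, which fixes C6 and gives the trans-decalin), the electrophilic tertiary α-keto C8 radical is then captured on its exo face (anti to the lactone bridge, so the C8 methyl ends axial) by the nucleophilic CH of 9, and Ir(IV) oxidises the α-silyloxy radical to the ketone with loss of TMSBr in a redox-neutral cycle; the closest known reaction types are photoredox Giese reactions of glycosyl bromides, 6-endo radical cyclisations onto acryloyl ketones and radical alkylation of silyl enol ethers to 1,4-dicarbonyls.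

Step 7
Reactants: 12 tricyclic trione keto ester
Product: 13 C3-axial alcohol
Conditions: NaHMDS (1.05 equiv), THF, −78 °C; L-Selectride (1.2 equiv), −78 °C; quench 1 M HCl
Reagents that add atoms: none
Why: The β-keto ester is masked as its sodium enolate and the C9 ketone is shielded by two quaternary carbons, so the bulky borohydride reduces only the 4,4-dimethyl-3-ketone by equatorial attack and gives the axial C3 alcohol, as with 3-oxo-triterpenoids.

Step 8
Reactants: 13 C3-axial alcohol
Product: 15 tetracyclic cyclopentenone β-keto ester, via ketol 14 (not isolated)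
Conditions: LDA (3.3 equiv), THF, −78 → 0 °C; then 2 M HCl, THF, 40 °C
Reagents that add atoms: none
Why: In this intramolecular aldol condensation the Weiler-type γ-carbanion of the acetoacetate unit is the only nucleophile able to reach the only accessible ketone (C9), and acid dehydration removes the transient C9 stereocentre.

Step 9
Reactants: 15 tetracyclic cyclopentenone β-keto ester
Product: 16 C13-ethynyl cyclopentenone
Conditions: TMS-EBX, TBAF, THF, −78 °C → rt
Reagents that add atoms: TMS-EBX, C[Si](C)(C)C#CI1OC(=O)c2ccccc12
Why: Electrophilic alkynylation of the β-keto ester enolate with the hypervalent-iodine reagent EBX tolerates a neopentyl site, and attack anti to the angular C8 methyl (like α-face attack at C17 of steroids) sets the C13 quaternary centre.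

Step 10
Reactants: 16 C13-ethynyl cyclopentenone
Product: 17 9,11-epoxy ketone
Conditions: t-BuOOH, DBU, toluene, 0 °C → rt
Reagents that add atoms: tert-butyl hydroperoxide, CC(C)(C)OO
Why: In this Weitz–Scheffer nucleophilic epoxidation the peroxide adds axially to C9 from the face anti to the C8 methyl and the C10 lactone carbonyl, which places the C9 oxygen on the face of the ethynyl group.

Step 11
Reactants: 17 9,11-epoxy ketone
Product: 18 vinyl epoxide
Conditions: Ph3PCH3Br, KOt-Bu (3 equiv each), THF, 0 °C → rt
Reagents that add atoms: methyltriphenylphosphonium bromide, C[P+](c1ccccc1)(c1ccccc1)c1ccccc1.[Br-]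
Why: Wittig methylenation works here because the ketone cannot enolise, the ester and lactones are inert to the ylide, and no stereocentre changes.

Step 12
Reactants: 18 vinyl epoxide
Product: 19 C9 tertiary allylic alcohol
Conditions: SmI2 (2.5 equiv), THF–MeOH, −78 °C
Reagents that add atoms: none
Why: Single-electron reduction of the vinyl oxirane cleaves the allylic C11–O bond, and the allylsamarium is protonated at the CH2 terminus, so the C9–O configuration is kept and the C11=C12(CH3) alkene is formed.

Step 13
Reactants: 19 C9 tertiary allylic alcohol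
Product: 20 deacetyl derivative of the target
Conditions: PdCl2 (10 mol %), thiourea (10 mol %), CO (1 atm), acetone, 50 °C
Reagents that add atoms: carbon monoxide, [C-]#[O+]
Why: Pd(II)-catalysed cyclocarbonylation of an alkynol proceeds by alkoxycarbonyl-palladium formation, 6-exo syn insertion of the cis-disposed alkyne and protonolysis, which gives the bridged α-methylene δ-lactone without touching a stereocentre.

Step 14
Reactants: 20 deacetyl derivative of the target
Product: 21 target
Conditions: Ac2O, DMAP, pyridine, rt
Reagents that add atoms: acetic anhydride, CC(=O)OC(C)=O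
Why: DMAP-catalysed acetylation acts on the only free hydroxyl group (the axial C3–OH) with retention.

**Compound list**
1 | 4-methylpent-1-en-3-one | C=CC(=O)C(C)C | starting material
2 | tert-butyl(dimethyl)[(4-methylpenta-1,3-dien-3-yl)oxy]silane | C=CC(O[Si](C)(C)C(C)(C)C)=C(C)C | intermediate
3 | 5-hydroxyfuran-2(5H)-one (racemising lactol) | OC1OC(=O)C=C1 | starting material
4 | (5R)-5-[(1R,2S,5R)-menthyloxy]furan-2(5H)-one | O=C1C=C[C@H](O[C@@H]2C[C@H](C)CC[C@H]2C(C)C)O1 | intermediate
5 | cis-fused 5-(TBS-oxy)-3-(l-menthyloxy)-4,4-dimethyl-3a,4,7,7a-tetrahydro-2-benzofuran-1(3H)-one; H-3a, H-7a and the menthyloxy group all on one face | O=C1O[C@@H](O[C@@H]3C[C@H](C)CC[C@H]3C(C)C)[C@H]2[C@@H]1CC=C(O[Si](C)(C)C(C)(C)C)C2(C)C | intermediate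
6 | methacryloyl chloride | C=C(C)C(=O)Cl | starting material
7 | 7a-(2-methylprop-2-enoyl) derivative of 5; acyl group on the face that held H-7a (cis to H-3a and to the menthyloxy group) | C=C(C)C(=O)[C@]12CC=C(O[Si](C)(C)C(C)(C)C)C(C)(C)[C@H]1[C@H](O[C@@H]3C[C@H](C)CC[C@H]3C(C)C)OC2=O | intermediate
8 | methyl acetoacetate | CC(=O)CC(=O)OC | starting material
9 | methyl 3-(trimethylsilyloxy)but-2-enoate (E/Z) | COC(=O)C=C(C)O[Si](C)(C)C | intermediate
10 | 3-bromo analogue of 7 (menthyloxy replaced by Br, C–Br epimers) | C=C(C)C(=O)[C@]12CC=C(O[Si](C)(C)C(C)(C)C)C(C)(C)[C@H]1C(Br)OC2=O | intermediate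
11 | tricyclic TBS enol ether: trans-decalin, C6–O/C10–C(=O) γ-lactone bridge, C9 ketone, C8 with axial Me (syn to the lactone bridge) and equatorial CH(CO2Me)COMe, C2=C3 silyl enol ether (C13 epimers) | CC(=O)C(C(=O)OC)[C@@]1(C)C[C@@H]2OC(=O)[C@@]3(C1=O)CC=C(O[Si](C)(C)C(C)(C)C)C(C)(C)[C@@H]23 | intermediate
12 | tricyclic trione keto ester: as 11 with a C3 ketone (C13 epimers) | CC(=O)C(C(=O)OC)[C@@]1(C)C[C@@H]2OC(=O)[C@@]3(C1=O)CCC(=O)C(C)(C)[C@@H]23 | intermediate
13 | as 12 with an axial C3–OH (anti to the C10 lactone carbonyl, syn to H-5) | CC(=O)C(C(=O)OC)[C@@]1(C)C[C@@H]2OC(=O)[C@@]3(C1=O)CC[C@H](O)C(C)(C)[C@@H]23 | intermediate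
14 | ring-C ketol (C9–OH, C12 ketone; C9 and C13 undefined) | COC(=O)C1C(=O)CC2(O)[C@]1(C)C[C@@H]3OC(=O)[C@]24CC[C@H](O)C(C)(C)[C@@H]34 | intermediate
15 | tetracyclic C9=C11 cyclopentenone (C12 ketone) with CO2Me at C13 (enolisable) | COC(=O)C1C(=O)C=C2[C@]1(C)C[C@@H]3OC(=O)[C@]24CC[C@H](O)C(C)(C)[C@@H]34 | intermediate
16 | as 15 with quaternary C13: ethynyl anti and CO2Me syn to the C8 methyl | COC(=O)[C@@]1(C#C)C(=O)C=C2[C@]1(C)C[C@@H]3OC(=O)[C@]24CC[C@H](O)C(C)(C)[C@@H]34 | intermediate
17 | 9,11-epoxide of 16, oxygen on the ethynyl face (anti to the C8 methyl) | COC(=O)[C@@]1(C#C)C(=O)[C@@H]2O[C@]23[C@]1(C)C[C@@H]4OC(=O)[C@]35CC[C@H](O)C(C)(C)[C@@H]45 | intermediate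
18 | 12-methylene analogue of 17 (vinyl epoxide) | COC(=O)[C@@]1(C#C)C(=C)[C@@H]2O[C@]23[C@]1(C)C[C@@H]4OC(=O)[C@]35CC[C@H](O)C(C)(C)[C@@H]45 | intermediate
19 | C9 axial tertiary alcohol with C11=C12(CH3) alkene; OH cis to the C13 ethynyl group | COC(=O)[C@@]1(C#C)C(C)=C[C@]2(O)[C@]1(C)C[C@@H]3OC(=O)[C@]24CC[C@H](O)C(C)(C)[C@@H]34 | intermediate
20 | deacetyl derivative of the target (free C3–OH) | C=C1C(=O)O[C@@]23C=C(C)[C@]1(C(=O)OC)[C@@]2(C)C[C@@H]1OC(=O)[C@]32CC[C@H](O)C(C)(C)[C@@H]12 | intermediate
21 | target | C=C1C(=O)O[C@@]23C=C(C)[C@]1(C(=O)OC)[C@@]2(C)C[C@@H]1OC(=O)[C@]32CC[C@H](OC(C)=O)C(C)(C)[C@@H]12 | target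

**Step count:** 14 steps in total. The longest linear sequence is 12 steps (steps 2–4 and 6–14).

**Steps most likely to fail**

**Step 3 (a hindered diene terminus meets an only moderately reactive butenolide).** This fallback sets out from 4 and returns at 7, replacing steps 3 and 4.
- PhSLi adds to 4 anti to the menthyloxy group. The enolate is trapped with 6 to give the β-phenylthio α-methacryloyl lactone F1.
- mCPBA converts F1 into the sulfoxide F2. Warming in toluene causes syn-elimination to the 3-methacryloyl butenolide F3.
- F3 is a doubly activated dienophile and should take up 2 at or below room temperature. The facial and regiochemical bias is the same as in step 3, and the cycloaddition itself builds the C10 quaternary centre of 7.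

**Step 6 (intermolecular capture of the tertiary radical).** This fallback sets out from 10 and returns at 13. It exchanges the roles of radical and acceptor.
- (TMS)3SiH/AIBN cyclises 10 reductively to the tricyclic ketone TBS enol ether F4. Treatment with 1 M HCl gives the 3,9-diketone F5.
- L-Selectride gives the axial alcohol F6. TMSOTf/Et3N gives the C8=C9 silyl enol ether silyl ether F7.
- CAN/NaHCO3 oxidises 8 to the electrophilic acetoacetyl radical. This radical adds to C8 of F7 from the exo face, and mild acid work-up gives 13.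

**Step 8 (polyanion aldol onto a ketone flanked by two quaternary carbons).** This fallback sets out from 13 and returns at 16.
- C13 is blocked first with TMS-EBX/TBAF to give the open-chain ethynyl keto ester F8. The C13 epimers are separated at this point.
- The only enolisable site left is the acetyl CH3. Catalytic KOt-Bu in t-BuOH can therefore run a reversible aldol through the ethynyl ketol F9, followed by E1cB dehydration, to give 16 directly.

**Further compounds**
F1 | step 3 | β-phenylthio α-methacryloyl menthyloxy lactone (SPh trans to the menthyloxy group, C-α enolisable) | C=C(C)C(=O)C1C(=O)O[C@@H](O[C@@H]2C[C@H](C)CC[C@H]2C(C)C)[C@@H]1Sc1ccccc1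
F2 | step 3 | sulfoxide of F1 (S epimers) | C=C(C)C(=O)C1C(=O)O[C@@H](O[C@@H]2C[C@H](C)CC[C@H]2C(C)C)[C@@H]1S(=O)c1ccccc1
F3 | step 3 | (5R)-3-methacryloyl-5-(l-menthyloxy)furan-2(5H)-one | C=C(C)C(=O)C1=C[C@H](O[C@@H]2C[C@H](C)CC[C@H]2C(C)C)OC1=O
F4 | step 6 | tricyclic C9 ketone lactone with C2=C3 TBS enol ether (C8–H epimerisable) | CC1C[C@@H]2OC(=O)[C@@]3(C1=O)CC=C(O[Si](C)(C)C(C)(C)C)C(C)(C)[C@@H]23
F5 | step 6 | tricyclic 3,9-diketone lactone | CC1C[C@@H]2OC(=O)[C@@]3(C1=O)CCC(=O)C(C)(C)[C@@H]23
F6 | step 6 | tricyclic C9 ketone lactone with axial C3–OH | CC1C[C@@H]2OC(=O)[C@@]3(C1=O)CC[C@H](O)C(C)(C)[C@@H]23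
F7 | step 6 | C8=C9 TMS enol ether, C3 TMS ether | CC1=C(O[Si](C)(C)C)[C@]23CC[C@H](O[Si](C)(C)C)C(C)(C)[C@H]2[C@H](C1)OC3=O
F8 | step 8 | open-chain C13-ethynyl keto ester (desired C13 epimer) | CC(=O)[C@](C#C)(C(=O)OC)[C@@]1(C)C[C@@H]2OC(=O)[C@@]3(C1=O)CC[C@H](O)C(C)(C)[C@@H]23
F9 | step 8 | C13-ethynyl ring-C ketol (C9 undefined) | COC(=O)[C@@]1(C#C)C(=O)CC2(O)[C@]1(C)C[C@@H]3OC(=O)[C@]24CC[C@H](O)C(C)(C)[C@@H]34
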